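**Retrosynthetic overview**

1. Target 35 ⇐ fluoride desilylation of 34 ⇐ ionic hydrogenation of the bridged silyl ketal 33, which sets C9 by hydride delivery from the lactone face.
2. 33 ⇐ C1–C2 bond by intramolecular samarium Reformatsky aldol of bromo aldehyde 31; this closes the C2–C3–C4 bridge (oxepane and seven-membered lactone rings at once) and sets C1 and C2.
3. 31 ⇐ monocyclic silyl ketal 27 ⇐ C9–C1′ bond from side-chain alkyllithium 23 and lactide 22. Enabling feature: the ring O8–C9–C5–O6–C7(=O)–C1 is a 1,4-dioxane-2,5-dione (lactide) whose C9 carbonyl has been alkylated and reduced. In 22 only C1 carries an acidic hydrogen, so the C7 carbonyl can be masked as its enolate while the C9 carbonyl, next to quaternary C5, takes the carbanion.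
4. 22 ⇐ hydroxy acid 6 ((R)-linalool supplies C5) + α-bromoacyl chloride 14 (Z-selective Wittig); the nucleophile comes from (Z)-3-methylpent-2-en-4-yn-1-ol.
5. Ring order: 1,4-dioxane ring first (step 13), then the carbon bridge that completes the bicyclo[3.2.2] system (step 18).

Key step: step 14

Remark: locants C1–C9 are those of the 6,8-dioxabicyclo[3.2.2]nonan-7-one core of the target (C1 quaternary carbon with the 4-methylpentenyl chain, C2 carbinol, C5 methyl-bearing carbon, O6–C7(=O) lactone, O8–C9 ether) and are used for the corresponding atoms of all precursors; TBDPS = tert-butyldiphenylsilyl, TES = triethylsilyl, PMB = 4-methoxybenzyl; commercial (R)-linalool is assumed to be enriched to the required enantiomeric purity.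

**Route**

Step 1
Reactants: 1 (R)-linalool
Product: 3 (4R)-4-methylhex-5-ene-1,4-diol, via (4R)-4-hydroxy-4-methylhex-5-enal 2 (not isolated)
Conditions: O3 (1 equiv, Sudan III end point), CH2Cl2/MeOH, −78 °C; then NaBH4, −78 °C to rt
Reagents that add atoms: ozone, [O-][O+]=O
Why: Ozonolysis with reductive work-up should cleave the electron-rich trisubstituted alkene in preference to the vinyl group next to the tertiary alcohol, and the linalool stereocentre (future C5) is not touched.

Step 2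
Reactants: 3 (4R)-4-methylhex-5-ene-1,4-diol
Product: 4 (3R)-6-[(4-methoxybenzyl)oxy]-3-methylhex-1-en-3-ol
Conditions: NaH (1.05 equiv), PMBCl, Bu4NI (cat.), THF/DMF, 0 °C
Reagents that add atoms: 4-methoxybenzyl chloride, COc1ccc(CCl)cc1
Why: Williamson etherification should occur at the primary alkoxide because the tertiary allylic alkoxide is too hindered.

Step 3
Reactants: 4 (3R)-6-[(4-methoxybenzyl)oxy]-3-methylhex-1-en-3-ol
Product: 5 (2R)-2-hydroxy-5-[(4-methoxybenzyl)oxy]-2-methylpentanal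
Conditions: O3, CH2Cl2, −78 °C (Sudan III end point); then PPh3
Reagents that add atoms: ozone, [O-][O+]=O
Why: Ozonolysis of the remaining vinyl group with phosphine work-up should give the α-hydroxy aldehyde, and the indicator dye limits ozone exposure of the PMB ring.

Step 4
Reactants: 5 (2R)-2-hydroxy-5-[(4-methoxybenzyl)oxy]-2-methylpentanal
Product: 6 (2R)-2-hydroxy-5-[(4-methoxybenzyl)oxy]-2-methylpentanoic acid
Conditions: NaClO2, NaH2PO4, 2-methylbut-2-ene, t-BuOH/H2O, 0 °C to rt
Reagents that add atoms: sodium chlorite, [Na+].[O-]Cl=O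
Why: Pinnick oxidation converts the aldehyde to the acid under buffered conditions that leave the PMB ether and the quaternary carbinol intact.

Step 5
Reactants: 7 hydroxyacetone
Product: 8 1-[(tert-butyldiphenylsilyl)oxy]propan-2-one
Conditions: TBDPSCl, imidazole, CH2Cl2, 0 °C to rt
Reagents that add atoms: tert-butyl(chloro)diphenylsilane, CC(C)(C)[Si](Cl)(c1ccccc1)c1ccccc1
Why: Standard silylation of a primary alcohol.

Step 6
Reactants: 8 1-[(tert-butyldiphenylsilyl)oxy]propan-2-one; 9 (4-carboxybutyl)triphenylphosphonium bromide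
Product: 11 (5Z)-7-[(tert-butyldiphenylsilyl)oxy]-6-methylhept-5-enoic acid, via phosphorus ylide carboxylate 10 (not isolated)
Conditions: 9, NaHMDS (2.1 equiv), THF, 0 °C; then 8, −78 °C to rt; aq HCl
Reagents that add atoms: none
Why: Wittig olefination of an α-silyloxy methyl ketone with a non-stabilised ylide is expected to be Z-selective, placing the chain cis to the CH2OSi group as the C1 side chain requires.

Step 7
Reactants: 11 (5Z)-7-[(tert-butyldiphenylsilyl)oxy]-6-methylhept-5-enoic acid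
Product: 13 (5Z)-2-bromo-7-[(tert-butyldiphenylsilyl)oxy]-6-methylhept-5-enoic acid (racemic), via dilithium enediolate 12 (not isolated)
Conditions: LDA (2.2 equiv), THF, −78 to 0 °C; CBr4, −78 °C; aq HCl
Reagents that add atoms: carbon tetrabromide, BrC(Br)(Br)Br
Why: Electrophilic α-bromination of the carboxylic acid dianion should leave the alkene alone; the new centre is racemic and is enolised later.

Step 8
Reactants: 13 (5Z)-2-bromo-7-[(tert-butyldiphenylsilyl)oxy]-6-methylhept-5-enoic acid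
Product: 14 (5Z)-2-bromo-7-[(tert-butyldiphenylsilyl)oxy]-6-methylhept-5-enoyl chloride
Conditions: (COCl)2, DMF (cat.), CH2Cl2, 0 °C to rt
Reagents that add atoms: oxalyl chloride, ClC(=O)C(Cl)=O
Why: Standard acid chloride formation; used crude.

Step 9
Reactants: 15 (2Z)-3-methylpent-2-en-4-yn-1-ol
Product: 16 tert-butyl{[(2Z)-3-methylpent-2-en-4-yn-1-yl]oxy}diphenylsilane
Conditions: TBDPSCl, imidazole, CH2Cl2, 0 °C to rt
Reagents that add atoms: tert-butyl(chloro)diphenylsilane, CC(C)(C)[Si](Cl)(c1ccccc1)c1ccccc1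
Why: Standard silylation; the Z-trisubstituted alkene of the C9 side chain is bought in.

Step 10
Reactants: 16 tert-butyl{[(2Z)-3-methylpent-2-en-4-yn-1-yl]oxy}diphenylsilane
Product: 17 tert-butyl{[(2Z)-3-methylpenta-2,4-dien-1-yl]oxy}diphenylsilane
Conditions: H2 (1 atm), Pb-poisoned Pd/CaCO3, quinoline, hexane/EtOAc, rt
Reagents that add atoms: none
Why: Semi-hydrogenation of the terminal alkyne should stop at the vinyl group and not touch the trisubstituted alkene geometry.

Step 11
Reactants: 17 tert-butyl{[(2Z)-3-methylpenta-2,4-dien-1-yl]oxy}diphenylsilane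
Product: 19 (3Z)-5-[(tert-butyldiphenylsilyl)oxy]-3-methylpent-3-en-1-ol, via B-alkyl-9-borabicyclo[3.3.1]nonane 18 (not isolated)
Conditions: 9-BBN, THF, 0 °C to rt; then NaOH, H2O2, 0 °C
Reagents that add atoms: hydrogen peroxide, OO
Why: Hydroboration–oxidation with a bulky borane should occur only at the monosubstituted terminal alkene, anti-Markovnikov.

Step 12
Reactants: 19 (3Z)-5-[(tert-butyldiphenylsilyl)oxy]-3-methylpent-3-en-1-ol
Product: 20 tert-butyl{[(2Z)-5-iodo-3-methylpent-2-en-1-yl]oxy}diphenylsilane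
Conditions: I2, PPh3, imidazole, CH2Cl2, 0 °C
Reagents that add atoms: iodine, II
Why: Appel iodination of a primary alcohol.

Step 13
Reactants: 6 (2R)-2-hydroxy-5-[(4-methoxybenzyl)oxy]-2-methylpentanoic acid; 14 (5Z)-2-bromo-7-[(tert-butyldiphenylsilyl)oxy]-6-methylhept-5-enoyl chloride
Product: 22 (3R,6RS)-6-{(3Z)-5-[(tert-butyldiphenylsilyl)oxy]-4-methylpent-3-en-1-yl}-3-{3-[(4-methoxybenzyl)oxy]propyl}-3-methyl-1,4-dioxane-2,5-dione, via O-(2-bromoacyl) hydroxy acid 21 (not isolated)
Conditions: pyridine, DMAP (cat.), CH2Cl2, 0 °C to rt; then NaHCO3, DMF (high dilution), rt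
Reagents that add atoms: none
Why: O-acylation of the tertiary α-hydroxy acid followed by intramolecular carboxylate SN2 displacement of the α-bromide (6-exo-tet) is the classical synthesis of unsymmetrical 1,4-dioxane-2,5-diones; the future C1 forms as both epimers, which is harmless because it is enolised in steps 14, 15 and 18.

Step 14
Reactants: 22 the 1,4-dioxane-2,5-dione of step 13; 20 tert-butyl{[(2Z)-5-iodo-3-methylpent-2-en-1-yl]oxy}diphenylsilane
Product: 27 (6R)-3-{(3Z)-5-[(tert-butyldiphenylsilyl)oxy]-4-methylpent-3-en-1-yl}-5-{(3Z)-5-[(tert-butyldiphenylsilyl)oxy]-3-methylpent-3-en-1-yl}-6-{3-[(4-methoxybenzyl)oxy]propyl}-6-methyl-5-[(triethylsilyl)oxy]-1,4-dioxan-2-one (epimers at C3 and C5 of the ring), via homoallylic lithium reagent 23 (not isolated), via lithium enolate of 22 24 (not isolated), via dilithio tetrahedral adduct 25 (not isolated), via bis-O-triethylsilyl adduct 26 (not isolated)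
Conditions: 20, t-BuLi (2.0 equiv), Et2O/pentane, −78 °C; separately 22, LiHMDS (1.05 equiv), THF, −78 °C; combine at −78 °C; TESOTf (2.3 equiv), −78 to −40 °C; aq NaHCO3
Reagents that add atoms: triethylsilyl trifluoromethanesulfonate, CC[Si](CC)(CC)OS(=O)(=O)C(F)(F)F
Why: Proposed new method: LiHMDS removes the only acidic hydrogen of 22 (the C–H of the future C1, α to the future C7 carbonyl) so that this ester is masked as lithium enolate 24, and the primary alkyllithium 23 then adds to the remaining carbonyl (future C9), which cannot enolise because it is flanked by quaternary C5; the dilithio adduct 25 cannot collapse, since that would expel an enediolate, and is captured by TESOTf as the silyl ketal/silyl ketene acetal 26, whose ketene acetal is hydrolysed on work-up to give 27. The closest known reaction types are the addition of organolithiums to lactones with O-silyl capture of the tetrahedral intermediate (lactol chemistry used for C-glycosides) and the use of an enolate as an in situ protecting group while a nucleophile attacks a second carbonyl; the combination has not been shown on a 1,4-dioxane-2,5-dione. No ring is closed: the six-membered ring of 22 is kept and its C9 carbonyl is brought to the ketal level from which C9 is set in step 19. The new ketal centre (C9) and C1 are formed as mixtures by design, because C9 is ionised again in step 19 and C1 is re-enolised in steps 15 and 18, while the linalool-derived C5 is not involved. The step needs site selectivity between two ester carbonyls and mono-addition; the first is secured by the substitution pattern (hydrogen only at C1), the second by the enolate charge and the low temperature, which should keep the tetrahedral intermediate intact until it is silylated.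

Step 15
Reactants: 27 the silyl ketal lactone of step 14
Product: 29 (6R)-3-bromo-3-{(3Z)-5-[(tert-butyldiphenylsilyl)oxy]-4-methylpent-3-en-1-yl}-5-{(3Z)-5-[(tert-butyldiphenylsilyl)oxy]-3-methylpent-3-en-1-yl}-6-{3-[(4-methoxybenzyl)oxy]propyl}-6-methyl-5-[(triethylsilyl)oxy]-1,4-dioxan-2-one (diastereomer mixture), via lithium enolate of 27 28 (not isolated)
Conditions: LDA (1.1 equiv), THF, −78 °C; NBS, −78 °C; AcOH quench
Reagents that add atoms: N-bromosuccinimide, O=C1CCC(=O)N1Br
Why: α-Bromination of the lactone enolate installs a handle from which the C1 enolate can later be regenerated by reduction in the presence of an enolisable aldehyde, which a base could not do selectively.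

Step 16
Reactants: 29 the bromo lactone of step 15
Product: 30 (6R)-3-bromo-3-{(3Z)-5-[(tert-butyldiphenylsilyl)oxy]-4-methylpent-3-en-1-yl}-5-{(3Z)-5-[(tert-butyldiphenylsilyl)oxy]-3-methylpent-3-en-1-yl}-6-(3-hydroxypropyl)-6-methyl-5-[(triethylsilyl)oxy]-1,4-dioxan-2-one
Conditions: DDQ, CH2Cl2/pH 7 buffer, 0 °C
Reagents that add atoms: none
Why: Oxidative PMB cleavage is neutral and should spare the silyl ketal, the tertiary bromide, the silyl ethers and the trisubstituted alkenes.

Step 17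
Reactants: 30 the primary alcohol of step 16
Product: 31 (6R)-3-bromo-3-{(3Z)-5-[(tert-butyldiphenylsilyl)oxy]-4-methylpent-3-en-1-yl}-5-{(3Z)-5-[(tert-butyldiphenylsilyl)oxy]-3-methylpent-3-en-1-yl}-6-methyl-6-(3-oxopropyl)-5-[(triethylsilyl)oxy]-1,4-dioxan-2-one
Conditions: Dess–Martin periodinane, pyridine, CH2Cl2, 0 °C to rt
Reagents that add atoms: none
Why: Dess–Martin oxidation gives the aldehyde (future C2) under nearly neutral conditions.

Step 18
Reactants: 31 the bromo aldehyde of step 17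
Product: 33 (1R,2S,5R)-2-hydroxy-1-{(3Z)-5-[(tert-butyldiphenylsilyl)oxy]-4-methylpent-3-en-1-yl}-9-{(3Z)-5-[(tert-butyldiphenylsilyl)oxy]-3-methylpent-3-en-1-yl}-5-methyl-9-[(triethylsilyl)oxy]-6,8-dioxabicyclo[3.2.2]nonan-7-one (both C9 epimers), via samarium(III) enolate 32 (not isolated)
Conditions: SmI2 (2.2 equiv), THF, −78 °C; aq work-up
Reagents that add atoms: none
Why: Samarium diiodide should reduce the tertiary α-bromo lactone to enolate 32, which adds to the tethered aldehyde (intramolecular Reformatsky aldol) and closes the C2–C3–C4 bridge; C1 is fixed because the tether can reach only one face of the enolate, and C2 by a closed chair-like transition state in which samarium bridges the enolate oxygen and the aldehyde oxygen, placing the new hydroxyl syn to the lactone bridge.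

Step 19
Reactants: 33 the bridged silyl ketal of step 18
Product: 34 (1R,2S,5R,9S)-2-hydroxy-1-{(3Z)-5-[(tert-butyldiphenylsilyl)oxy]-4-methylpent-3-en-1-yl}-9-{(3Z)-5-[(tert-butyldiphenylsilyl)oxy]-3-methylpent-3-en-1-yl}-5-methyl-6,8-dioxabicyclo[3.2.2]nonan-7-one
Conditions: Et3SiH, BF3·OEt2, CH2Cl2, −78 to −20 °C
Reagents that add atoms: none
Why: The Lewis acid ionises the silyl ketal to the bridged oxocarbenium ion and triethylsilane should deliver hydride to C9 from the face turned toward the O6–C7 lactone bridge, which carries only the lone pairs of O6, and not from the face flanked by the C4 methylene (ionic hydrogenation as in lactol-to-C-glycoside reductions), so that hydrogen ends syn to the lactone and the side chain syn to the carbon bridge, as 9S requires.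

Step 20
Reactants: 34 the bis-silyl ether of step 19
Product: 35 (1R,2S,5R,9S)-2-hydroxy-1-[(3Z)-5-hydroxy-4-methylpent-3-en-1-yl]-9-[(3Z)-5-hydroxy-3-methylpent-3-en-1-yl]-5-methyl-6,8-dioxabicyclo[3.2.2]nonan-7-one (CNP0105745.1)
Conditions: HF·pyridine, THF/pyridine, 0 °C to rt
Reagents that add atoms: none
Why: Fluoride cleavage of both TBDPS ethers under buffered acidic conditions avoids base-induced retro-aldol or lactone migration in the β-hydroxy lactone.

**Compound list**

1 | (R)-linalool, (3R)-3,7-dimethylocta-1,6-dien-3-ol | CC(C)=CCC[C@@](C)(O)C=C | starting material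
2 | (4R)-4-hydroxy-4-methylhex-5-enal | O=CCC[C@@](C)(O)C=C | intermediate
3 | (4R)-4-methylhex-5-ene-1,4-diol | OCCC[C@@](C)(O)C=C | intermediate
4 | (3R)-6-[(4-methoxybenzyl)oxy]-3-methylhex-1-en-3-ol | COc1ccc(COCCC[C@@](C)(O)C=C)cc1 | intermediate
5 | (2R)-2-hydroxy-5-[(4-methoxybenzyl)oxy]-2-methylpentanal | COc1ccc(COCCC[C@@](C)(O)C=O)cc1 | intermediate
6 | (2R)-2-hydroxy-5-[(4-methoxybenzyl)oxy]-2-methylpentanoic acid | COc1ccc(COCCC[C@@](C)(O)C(O)=O)cc1 | intermediate
7 | hydroxyacetone | CC(=O)CO | starting material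
8 | 1-[(tert-butyldiphenylsilyl)oxy]propan-2-one | CC(=O)CO[Si](c1ccccc1)(c1ccccc1)C(C)(C)C | intermediate
9 | (4-carboxybutyl)triphenylphosphonium bromide | OC(=O)CCCC[P+](c1ccccc1)(c1ccccc1)c1ccccc1.[Br-] | starting material
10 | sodium 5-(triphenyl-λ5-phosphanylidene)pentanoate | [Na+].[O-]C(=O)CCCC=P(c1ccccc1)(c1ccccc1)c1ccccc1 | intermediate
11 | (5Z)-7-[(tert-butyldiphenylsilyl)oxy]-6-methylhept-5-enoic acid | OC(=O)CCC/C=C(C)\CO[Si](c1ccccc1)(c1ccccc1)C(C)(C)C | intermediate
12 | dilithium enediolate of 11 | [Li]OC(O[Li])=CCC/C=C(C)\CO[Si](c1ccccc1)(c1ccccc1)C(C)(C)C | intermediate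
13 | (5Z)-2-bromo-7-[(tert-butyldiphenylsilyl)oxy]-6-methylhept-5-enoic acid (racemic) | OC(=O)C(Br)CC/C=C(C)\CO[Si](c1ccccc1)(c1ccccc1)C(C)(C)C | intermediate
14 | (5Z)-2-bromo-7-[(tert-butyldiphenylsilyl)oxy]-6-methylhept-5-enoyl chloride | ClC(=O)C(Br)CC/C=C(C)\CO[Si](c1ccccc1)(c1ccccc1)C(C)(C)C | intermediate
15 | (2Z)-3-methylpent-2-en-4-yn-1-ol | C#C/C(C)=C\CO | starting material
16 | tert-butyl{[(2Z)-3-methylpent-2-en-4-yn-1-yl]oxy}diphenylsilane | C#C/C(C)=C\CO[Si](c1ccccc1)(c1ccccc1)C(C)(C)C | intermediate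
17 | tert-butyl{[(2Z)-3-methylpenta-2,4-dien-1-yl]oxy}diphenylsilane | C=C/C(C)=C\CO[Si](c1ccccc1)(c1ccccc1)C(C)(C)C | intermediate
18 | 9-{(3Z)-5-[(tert-butyldiphenylsilyl)oxy]-3-methylpent-3-en-1-yl}-9-borabicyclo[3.3.1]nonane | C(C/C(C)=C\CO[Si](c1ccccc1)(c1ccccc1)C(C)(C)C)B1C2CCCC1CCC2 | intermediate
19 | (3Z)-5-[(tert-butyldiphenylsilyl)oxy]-3-methylpent-3-en-1-ol | OCC/C(C)=C\CO[Si](c1ccccc1)(c1ccccc1)C(C)(C)C | intermediate
20 | tert-butyl{[(2Z)-5-iodo-3-methylpent-2-en-1-yl]oxy}diphenylsilane | ICC/C(C)=C\CO[Si](c1ccccc1)(c1ccccc1)C(C)(C)C | intermediate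
21 | (2R)-2-{[(5Z)-2-bromo-7-(TBDPS-oxy)-6-methylhept-5-enoyl]oxy}-5-[(4-methoxybenzyl)oxy]-2-methylpentanoic acid | COc1ccc(COCCC[C@@](C)(OC(=O)C(Br)CC/C=C(C)\CO[Si](c2ccccc2)(c2ccccc2)C(C)(C)C)C(O)=O)cc1 | intermediate
22 | (3R,6RS)-6-{(3Z)-5-(TBDPS-oxy)-4-methylpent-3-en-1-yl}-3-{3-[(4-methoxybenzyl)oxy]propyl}-3-methyl-1,4-dioxane-2,5-dione | COc1ccc(COCCC[C@@]2(C)OC(=O)C(CC/C=C(C)\CO[Si](c3ccccc3)(c3ccccc3)C(C)(C)C)OC2=O)cc1 | intermediate
23 | {(3Z)-5-[(tert-butyldiphenylsilyl)oxy]-3-methylpent-3-en-1-yl}lithium | [Li]CC/C(C)=C\CO[Si](c1ccccc1)(c1ccccc1)C(C)(C)C | intermediate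
24 | lithium enolate of 22 (enolised at the carbonyl next to the C–H carbon) | COc1ccc(COCCC[C@@]2(C)OC(O[Li])=C(CC/C=C(C)\CO[Si](c3ccccc3)(c3ccccc3)C(C)(C)C)OC2=O)cc1 | intermediate
25 | dilithio tetrahedral adduct of 23 and 24 | COc1ccc(COCCC[C@@]2(C)OC(O[Li])=C(CC/C=C(C)\CO[Si](c3ccccc3)(c3ccccc3)C(C)(C)C)OC2(O[Li])CC/C(C)=C\CO[Si](c3ccccc3)(c3ccccc3)C(C)(C)C)cc1 | intermediate
26 | bis-O-triethylsilyl derivative of 25 (silyl ketal and silyl ketene acetal) | COc1ccc(COCCC[C@@]2(C)OC(O[Si](CC)(CC)CC)=C(CC/C=C(C)\CO[Si](c3ccccc3)(c3ccccc3)C(C)(C)C)OC2(O[Si](CC)(CC)CC)CC/C(C)=C\CO[Si](c3ccccc3)(c3ccccc3)C(C)(C)C)cc1 | intermediate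
27 | (6R)-3-{(3Z)-5-(TBDPS-oxy)-4-methylpent-3-en-1-yl}-5-{(3Z)-5-(TBDPS-oxy)-3-methylpent-3-en-1-yl}-6-{3-[(4-methoxybenzyl)oxy]propyl}-6-methyl-5-[(triethylsilyl)oxy]-1,4-dioxan-2-one | COc1ccc(COCCC[C@@]2(C)OC(=O)C(CC/C=C(C)\CO[Si](c3ccccc3)(c3ccccc3)C(C)(C)C)OC2(O[Si](CC)(CC)CC)CC/C(C)=C\CO[Si](c3ccccc3)(c3ccccc3)C(C)(C)C)cc1 | intermediate
28 | lithium enolate of 27 | COc1ccc(COCCC[C@@]2(C)OC(O[Li])=C(CC/C=C(C)\CO[Si](c3ccccc3)(c3ccccc3)C(C)(C)C)OC2(O[Si](CC)(CC)CC)CC/C(C)=C\CO[Si](c3ccccc3)(c3ccccc3)C(C)(C)C)cc1 | intermediate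
29 | 3-bromo derivative of 27 | COc1ccc(COCCC[C@@]2(C)OC(=O)C(Br)(CC/C=C(C)\CO[Si](c3ccccc3)(c3ccccc3)C(C)(C)C)OC2(O[Si](CC)(CC)CC)CC/C(C)=C\CO[Si](c3ccccc3)(c3ccccc3)C(C)(C)C)cc1 | intermediate
30 | (6R)-3-bromo-6-(3-hydroxypropyl) analogue of 29 (PMB removed) | OCCC[C@@]1(C)OC(=O)C(Br)(CC/C=C(C)\CO[Si](c2ccccc2)(c2ccccc2)C(C)(C)C)OC1(O[Si](CC)(CC)CC)CC/C(C)=C\CO[Si](c2ccccc2)(c2ccccc2)C(C)(C)C | intermediate
31 | (6R)-3-bromo-6-(3-oxopropyl) analogue (aldehyde) | O=CCC[C@@]1(C)OC(=O)C(Br)(CC/C=C(C)\CO[Si](c2ccccc2)(c2ccccc2)C(C)(C)C)OC1(O[Si](CC)(CC)CC)CC/C(C)=C\CO[Si](c2ccccc2)(c2ccccc2)C(C)(C)C | intermediate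
32 | samarium(III) enolate from 31 | O=CCC[C@@]1(C)OC(O[Sm](I)I)=C(CC/C=C(C)\CO[Si](c2ccccc2)(c2ccccc2)C(C)(C)C)OC1(O[Si](CC)(CC)CC)CC/C(C)=C\CO[Si](c2ccccc2)(c2ccccc2)C(C)(C)C | intermediate
33 | (1R,2S,5R)-2-hydroxy-1-{(3Z)-5-(TBDPS-oxy)-4-methylpent-3-en-1-yl}-9-{(3Z)-5-(TBDPS-oxy)-3-methylpent-3-en-1-yl}-5-methyl-9-[(triethylsilyl)oxy]-6,8-dioxabicyclo[3.2.2]nonan-7-one | C/C(=C/CC[C@@]12OC(CC/C(C)=C\CO[Si](c3ccccc3)(c3ccccc3)C(C)(C)C)(O[Si](CC)(CC)CC)[C@@](C)(CC[C@@H]1O)OC2=O)CO[Si](c1ccccc1)(c1ccccc1)C(C)(C)C | intermediate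
34 | (1R,2S,5R,9S)-2-hydroxy-1-{(3Z)-5-(TBDPS-oxy)-4-methylpent-3-en-1-yl}-9-{(3Z)-5-(TBDPS-oxy)-3-methylpent-3-en-1-yl}-5-methyl-6,8-dioxabicyclo[3.2.2]nonan-7-one | C/C(=C/CC[C@@]12O[C@@H](CC/C(C)=C\CO[Si](c3ccccc3)(c3ccccc3)C(C)(C)C)[C@@](C)(CC[C@@H]1O)OC2=O)CO[Si](c1ccccc1)(c1ccccc1)C(C)(C)C | intermediate
35 | (1R,2S,5R,9S)-2-hydroxy-1-[(3Z)-5-hydroxy-4-methylpent-3-en-1-yl]-9-[(3Z)-5-hydroxy-3-methylpent-3-en-1-yl]-5-methyl-6,8-dioxabicyclo[3.2.2]nonan-7-one | C/C(=C/CC[C@@]12O[C@@H](CC/C(C)=C\CO)[C@@](C)(CC[C@@H]1O)OC2=O)CO | target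

**Step count and risks**

Total: 20 steps. Longest linear sequence: 12 steps (steps 1–4, then 13–20).

Most likely to fail:

1. Step 14 (proposed method). The α-acyloxy enolate may undergo 1,2-acyl migration (Chan-type) or ring fragmentation before the organolithium arrives, and partial collapse of the tetrahedral intermediate would lead to double addition or incomplete silyl capture. The fallback uses known reactions only, sets out from 6 and returns at 27. Amide coupling of 6 with N,O-dimethylhydroxylamine (EDC, HOBt) should give the N-methoxy-N-methylamide F1. Two equivalents of 23 (the first deprotonates the hydroxyl) should give the α-hydroxy ketone F2. Acylation of its tertiary hydroxyl with 14 (pyridine, DMAP) should give the bromo ester F3. Silver(I)-assisted hydrolysis of the α-bromide (AgOTf, aqueous acetone) should give the α-hydroxy ester, which is expected to close onto the ketone as the six-membered cyclic hemiketal F4. Silylation (TESOTf, 2,6-lutidine) then gives 27. The C–C bond is made here by acyl substitution on an open-chain amide before the ring exists, so no discrimination between two ring carbonyls is needed.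

2. Step 18. Protonation of the samarium enolate or ketyl-type reduction of the aldehyde may outrun the strained bridging closure, or closure may proceed through an open transition state and give the C2 epimer. The fallback sets out from 29 and returns at 33. Dehydrobromination (DBU) should give the alkylidene lactone F5; PMB removal (DDQ) the alcohol F6; Dess–Martin oxidation the aldehyde F7. Conjugate reduction with a copper hydride ([(Ph3P)CuH]6) then generates the C1 copper enolate regiospecifically, and this should add to the aldehyde in a reductive aldol cyclisation to give 33.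

3. Step 19. Hydride delivery to the destabilised oxocarbenium ion may show poor facial selectivity, and prolonged Lewis-acid exposure may ionise the allylic silyl ethers. The fallback sets out from 33 and returns at 34. Brief exchange of the silyloxy group for a phenylthio group (PhSH, BF3·OEt2, −78 °C) should give the mixed O,S-ketal F8. Radical reduction (Bu3SnH, AIBN, toluene, 80 °C) then proceeds through the α-alkoxy radical at C9, and hydrogen-atom transfer from the small tin hydride should occur from the open lactone face to give 34.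

Further compounds
F1 | step 14 | (2R)-2-hydroxy-N-methoxy-5-[(4-methoxybenzyl)oxy]-N,2-dimethylpentanamide | COc1ccc(COCCC[C@@](C)(O)C(=O)N(C)OC)cc1
F2 | step 14 | (2R,7Z)-2-hydroxy-9-(TBDPS-oxy)-1-[(4-methoxybenzyl)oxy]... α-hydroxy ketone from F1 and 23 | COc1ccc(COCCC[C@@](C)(O)C(=O)CC/C(C)=C\CO[Si](c2ccccc2)(c2ccccc2)C(C)(C)C)cc1
F3 | step 14 | 2-bromoacyl ester of F2 at the tertiary hydroxyl | COc1ccc(COCCC[C@@](C)(OC(=O)C(Br)CC/C=C(C)\CO[Si](c2ccccc2)(c2ccccc2)C(C)(C)C)C(=O)CC/C(C)=C\CO[Si](c2ccccc2)(c2ccccc2)C(C)(C)C)cc1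
F4 | step 14 | cyclic hemiketal, 5-hydroxy analogue of 27 | COc1ccc(COCCC[C@@]2(C)OC(=O)C(CC/C=C(C)\CO[Si](c3ccccc3)(c3ccccc3)C(C)(C)C)OC2(O)CC/C(C)=C\CO[Si](c3ccccc3)(c3ccccc3)C(C)(C)C)cc1
F5 | step 18 | 3-alkylidene lactone from 29 by loss of HBr | COc1ccc(COCCC[C@@]2(C)OC(=O)C(=CC/C=C(C)\CO[Si](c3ccccc3)(c3ccccc3)C(C)(C)C)OC2(O[Si](CC)(CC)CC)CC/C(C)=C\CO[Si](c3ccccc3)(c3ccccc3)C(C)(C)C)cc1
F6 | step 18 | primary alcohol from F5 | OCCC[C@@]1(C)OC(=O)C(=CC/C=C(C)\CO[Si](c2ccccc2)(c2ccccc2)C(C)(C)C)OC1(O[Si](CC)(CC)CC)CC/C(C)=C\CO[Si](c2ccccc2)(c2ccccc2)C(C)(C)C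
F7 | step 18 | aldehyde from F6 | O=CCC[C@@]1(C)OC(=O)C(=CC/C=C(C)\CO[Si](c2ccccc2)(c2ccccc2)C(C)(C)C)OC1(O[Si](CC)(CC)CC)CC/C(C)=C\CO[Si](c2ccccc2)(c2ccccc2)C(C)(C)C
F8 | step 19 | 9-(phenylsulfanyl) analogue of 33 (mixed O,S-ketal) | C/C(=C/CC[C@@]12OC(CC/C(C)=C\CO[Si](c3ccccc3)(c3ccccc3)C(C)(C)C)(Sc3ccccc3)[C@@](C)(CC[C@@H]1O)OC2=O)CO[Si](c1ccccc1)(c1ccccc1)C(C)(C)C
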